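The rate constants come from no measurement; the flask was simulated.

An exponent of 0.172 was my starting point for this flask. In it, substrate, dissolved gas and free catalyst make product, pairs of free catalyst die to spent catalyst, and added ligand holds some free catalyst as idle complex.

substrate 31 mM; gas phase 1.2 mM (held); free catalyst 31 µM; added ligand 51 µM; time 15 h

1. amount of product at 15 h, in percent of the substrate charged
2. concentration of dissolved gas in solution at 15 h, in percent of saturation

- where a step has two of a species, its rate is k times that concentration squared, and two are used at each turn
- at the start none of the gas is dissolved
- run time (flask): 15 h

    substrate + dissolved gas + free catalyst → free catalyst + product (k1 = 6.19 × 10⁵ L² mol⁻² h⁻¹)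
    2 free catalyst → spent catalyst (k2 = 2160 L mol⁻¹ h⁻¹)
    free catalyst + added ligand ⇌ idle complex (K3 = 9400 L mol⁻¹, k3 = 1880 L mol⁻¹ h⁻¹)
    gas phase ⇌ dissolved gas, rate k4*(csat - [dissolved gas]) (k4 = 2.49 h⁻¹, csat = 1.2 mM)

I divided the substrate's pseudo-first-order loss by the catalyst's second-order loss, and time dropped out. The quotient, with gas at saturation, is the yield exponent: the constant of the working step times the saturation concentration, over 2 times the constant of catalyst death. In fractions of the charge:

ln(substrate left) = exponent × ln(catalyst left)

This looked odd at first, since the crossing of gas into a solution kept empty could deliver at most 145 % of the substrate charged by 15 h, yet so small an exponent promised little product. I refined the exponent for this flask, taking free plus idle catalyst as the working catalyst: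

free share of working catalyst, ligand as charged: 0.676

working catalyst left at 15 h: 0.521

gas fraction of saturation, transfer against consumption, at the start: 0.807

the same at 15 h: 92.2 %

mean gas fraction: 0.865

exponent × gas fraction / free share: 0.220

product fraction: 13.3 %

So the oddity cleared: the gas on offer stood above what the dying catalyst could turn over.

The forecast gave 13.4 % of product (range 12 % to 15 %) and 94 % of saturation (range 92 % to 95.5 %), holding that “Gas transfer outruns consumption”.

The flask gave 13.3 % and 93.8 %, inside both ranges.

The neighbouring flask held the same charge and was read at 25 h. The bare exponent 0.172 holds no reading time, but the corrected one does, through its mean gas fraction, so I reckoned that again. By the same law, working catalyst fell to 0.395, the mean gas fraction stood at 0.874, the corrected exponent at 0.222, and the product fraction came to 0.186. The neighbouring flask itself held free catalyst at 24.7 % and idle complex at 12.4 % of the catalyst charged, and its product stood at 18.4 %.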